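The runs come from a simulation for an exercise, noise included.

At early times the earlier runs already show a gap in the balance. At 0.833 h the spring run has 88.4 % of its charge still free and 6.0 % in chains, together 94.4 %.

all flasks: initiator 10 mol%
- spring: free monomer 0.065 M; run made earlier
- midnight: free monomer 0.098 M; run made earlier
- flask: free monomer 0.13 M; time 8.0 h

| run | time / h | monomer in chains / % | free monomer / % |
|---|---|---|---|
| spring | 0.833 | 6.0 | 88.4 |
| spring | 1.50 | 9.8 | 80.8 |
| spring | 2.50 | 12.4 | 71.9 |
| spring | 3.00 | 14.3 | 67.5 |
| spring | 4.00 | 16.6 | 60.0 |
| spring | 5.00 | 20.1 | 55.0 |
| midnight | 0.333 | 4.7 | 93.3 |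
| midnight | 1.00 | 10.5 | 83.3 |
| midnight | 1.50 | 13.9 | 75.7 |
| midnight | 2.50 | 19.6 | 65.5 |
| midnight | 4.00 | 25.5 | 52.9 |
| midnight | 5.00 | 29.6 | 45.7 |

(scatter of a reading: 0.5 percentage points)

- average number of monomer units in a chain (chains begun, living or dead) at 8.0 h
- part of the free monomer that has reacted at 8.0 h

- the average divides the monomer in chains by the number of chains begun, living and dead together
- the analysis behind the earlier runs scatters by 0.5 percentage points, standard deviation
- the earlier runs do not show the number of chains; that part of a forecast is a guess

Two chemists dispute the flask, and both work with the log drop, ln(charged/left). The first holds to one step: reacted free monomer enters chains, so the drop scales with charge and time. The spring run drops 0.598 by 5.00 h. Scaled, that gives 1.91 for the flask, so 85.2 % reacted.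

The second objects. The same scaling gives the midnight run 0.901, but its readings give 0.783. Also, at 5.00 h, 24.7 % of the midnight charge is neither free nor in chains, against a scatter of 0.5 percentage points.

She therefore holds to two pseudo-first-order channels, which share the drop as they share the reacted monomer. The side channel takes 0.0662 /h in the spring run and 0.0712 /h in the midnight run, so she takes the mean, 0.0687 /h. The chain channel, divided by the charge, reads 0.822 /M/h and 0.871 /M/h. Their mean is 0.846 /M/h, the chain constant: log drop into chains per hour per molar of free monomer charged, at this loading. For the flask her drop is 1.43, so 76.1 % reacted. The runs do not show chains begun, so dp stays a guess.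

The forecast sides with her: 76 % reacted (range 72 % to 79 %) and dp 5 (range 4.2 to 8), with this caution: “Incomplete initiation would raise it, and the runs cannot show this”.

The flask gives 76.7 % reacted and dp 5.91.

    free monomer → uncatalysed product (k = 0.00121 /min)
    free monomer + living end → monomer in chains + living end, rate k2*[living end]*[free monomer] (k = 0.167 /M/min)
    initiator → spent initiator (k = 0.00910 /min)
    free monomer + initiator → living end + monomer in chains (k = 0.297 /M/min)

A neighbour flask charged with 25 mol% of initiator tests the chain constant, and it is where the one-step view stands nearer. Taking the chain constant as proportional to loading, its chain channel is 2.50 times larger, the drop is 2.75, and 6.39 % stays free. That neighbour shows 6.5 % free, 75.2 % in chains and 18.4 % in uncatalysed product. Chains thus hold 80.3 % of what reacted, more than the 61.2 % in the flask. That neighbour's dp is 3.88.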